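**Retrosynthetic overview**

1. Numbering (germacrane type): C1 furanone C=O, C2 furanone =CH, C3 furanone =C–O, C4 CH(CH3), C5 CH2, C6 CH–O(ester), C7=C11 butenolide C=C, C12 lactone C=O, C13 CH2OH, C8 enol-lactone carbon, C9 =CH, C10 C(CH3)–O; target 26 ⇐ esterification of C6–OH and removal of two 4-methoxybenzyl (PMB) ethers from tricyclic alcohol 22.
2. Key disconnection: 22 ⇐ bicyclic dilactone 20 by cutting C1–C2 and O–C10 together. The feature that allows it: the C6 oxygen is 1,5 to C1, so it can hold the C1 acyl group as a seven-membered enoate lactone (ring O–C1–C10=C9–C8–C7–C6), from which the C3 methyl-ketone enolate (unit O–C3=C2) takes it through a seven-membered transition state; C8 of the butenolide is an acetal carbon whose acetate is vinylogous to C10 through C9=C10.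
3. 20 ⇐ furan 17 (singlet oxygen turns the furan C8–C7–C11–C12 into the butenolide); 17 ⇐ 16 by intramolecular Horner–Wadsworth–Emmons closure of the seven-membered lactone at C9=C10.
4. The C4/C6 chain ⇐ furan aldehyde 7 by asymmetric 2-(ethoxycarbonyl)allylation (C6), hydrogenation of the α-methylene γ-lactone (C4) and MeLi opening (C2); furan 4 ⇐ Feist–Benary synthesis from 1 and 2.
5. Order of ring formation: furan (latent butenolide) → γ-lactone (temporary) → seven-membered lactone (temporary tether) → butenolide → ten-membered carbocycle and 3(2H)-furanone together in step 12.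

Key step: step 12

Remark on the chemistry: the acetal carbon C8 of 19, 20 and 21 and the phosphonate α-carbon of 14–16 are stereochemically undefined (mixtures); both become sp2 later, so this is without consequence.

**Route**

Step 1
Reactants: 1 methyl 4,4-dimethoxy-3-oxobutanoate; 2 1,3-dichloropropan-2-one
Product: 4 methyl 4-(chloromethyl)-2-(dimethoxymethyl)furan-3-carboxylate, via hydroxydihydrofuran 3 (not isolated)
Conditions: pyridine, MeOH, 50 °C; then TsOH·H2O (cat.), MeOH, rt
Reagents that add atoms: none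
Why: Feist–Benary furan synthesis, in which the active methylene of 1 adds to the ketone of 2, the enol oxygen displaces one chloride to give 3, and acid dehydration aromatises, so the acetal carbon C9 sits on C8, the ester carbon C6 on C7, C13 on C11 and C12 keeps its hydrogen; no stereocentre is formed.

Step 2
Reactants: 4 methyl 4-(chloromethyl)-2-(dimethoxymethyl)furan-3-carboxylate
Product: 5 methyl 2-(dimethoxymethyl)-4-{[(4-methoxybenzyl)oxy]methyl}furan-3-carboxylate
Conditions: 4-MeOC6H4CH2OH, NaH, Bu4NI (cat.), THF, 0 °C → rt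
Reagents that add atoms: 4-methoxybenzyl alcohol, COc1ccc(CO)cc1
Why: Williamson ether synthesis on the activated furylmethyl chloride, run cold so that ester exchange should stay minor.

Step 3
Reactants: 5 methyl 2-(dimethoxymethyl)-4-{[(4-methoxybenzyl)oxy]methyl}furan-3-carboxylate
Product: 6 [2-(dimethoxymethyl)-4-{[(4-methoxybenzyl)oxy]methyl}furan-3-yl]methanol
Conditions: i-Bu2AlH (2.2 equiv), CH2Cl2, −78 °C; aq. potassium sodium tartrate
Reagents that add atoms: none
Why: Hydride reduction of the ester to the primary alcohol by i-Bu2AlH, to which the acetal and the PMB ether are inert.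

Step 4
Reactants: 6 [2-(dimethoxymethyl)-4-{[(4-methoxybenzyl)oxy]methyl}furan-3-yl]methanol
Product: 7 2-(dimethoxymethyl)-4-{[(4-methoxybenzyl)oxy]methyl}furan-3-carbaldehyde
Conditions: MnO2 (excess), CH2Cl2, rt
Reagents that add atoms: none
Why: MnO2 oxidation of a furylic (benzylic-type) alcohol should stop cleanly at the aldehyde C6.

Step 5
Reactants: 7 2-(dimethoxymethyl)-4-{[(4-methoxybenzyl)oxy]methyl}furan-3-carbaldehyde; 8 ethyl 2-(bromomethyl)acrylate
Product: 11 (5S)-5-[2-(dimethoxymethyl)-4-{[(4-methoxybenzyl)oxy]methyl}furan-3-yl]-3-methylideneoxolan-2-one, via silyl ether 9 (not isolated), via hydroxy ester 10 (not isolated)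
Conditions: CrCl2 (10 mol %), chiral 1,8-bis(oxazolinyl)carbazole ligand (12 mol %, enantiomer that gives the S alcohol), Mn, Me3SiCl, THF, rt; then Bu4NF, THF, 0 °C
Reagents that add atoms: none
Why: Catalytic asymmetric Nozaki–Hiyama–Kishi-type 2-(ethoxycarbonyl)allylation forms C5–C6, the chiral chromium complex choosing the aldehyde face and so setting C6 (S); fluoride then frees the alkoxide, which lactonises onto the ethyl ester.

Step 6
Reactants: 11 (5S)-α-methylene lactone
Product: 12 (3S,5S)-5-[2-(dimethoxymethyl)-4-{[(4-methoxybenzyl)oxy]methyl}furan-3-yl]-3-methyloxolan-2-one (cis)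
Conditions: H2 (1 atm), RhCl(PPh3)3 (5 mol %), benzene–EtOH, rt
Reagents that add atoms: none
Why: Homogeneous hydrogenation of the 1,1-disubstituted exocyclic alkene (furan and PMB ether untouched) should deliver hydrogen to the face anti to the C6 furyl group, giving the cis lactone and thereby C4 (S).

Step 7
Reactants: 12 (3S,5S)-cis lactone
Product: 13 (3S,5S)-5-hydroxy-5-[2-(dimethoxymethyl)-4-{[(4-methoxybenzyl)oxy]methyl}furan-3-yl]-3-methylpentan-2-one (in equilibrium with its cyclic hemiketal)
Conditions: MeLi (1.05 equiv), THF, −78 °C; aq. NH4Cl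
Reagents that add atoms: methyllithium, [Li]C
Why: Mono-addition of MeLi to a γ-lactone, whose tetrahedral lithium lactolate persists at −78 °C until the quench, gives the C3 methyl ketone (C2 introduced) and frees C6–OH without touching C4.

Step 8
Reactants: 13 (3S,5S)-hydroxy ketone; 14 2-(diethoxyphosphoryl)propanoic acid
Product: 15 (1S,3S)-1-[2-(dimethoxymethyl)-4-{[(4-methoxybenzyl)oxy]methyl}furan-3-yl]-3-methyl-4-oxopentyl 2-(diethoxyphosphoryl)propanoate
Conditions: DCC, DMAP (cat.), CH2Cl2, 0 °C → rt
Reagents that add atoms: none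
Why: Steglich esterification acylates the secondary C6 hydroxyl of the open-chain tautomer (the hemiketal hydroxyl is tertiary and inert), placing C1 and C10 on the C6 oxygen as the tether.

Step 9
Reactants: 15 phosphonate ester acetal
Product: 16 (1S,3S)-1-[2-formyl-4-{[(4-methoxybenzyl)oxy]methyl}furan-3-yl]-3-methyl-4-oxopentyl 2-(diethoxyphosphoryl)propanoate
Conditions: oxalic acid (aq.), THF, rt
Reagents that add atoms: water, O
Why: Mild acid-catalysed hydrolysis of the furfural-type dimethyl acetal frees the C9 aldehyde while ester, phosphonate and PMB ether survive.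

Step 10
Reactants: 16 aldehyde phosphonate
Product: 17 (4S,6S)-furan-fused oxepinone: seven-membered lactone O–C1(=O)–C10(CH3)=C9H–C8(furan)–C7(furan)–C6H, (Z) at C9=C10, C6 carrying the (2S)-2-methyl-3-oxobutyl chain and furan C11 carrying CH2OPMB
Conditions: K2CO3, 18-crown-6, toluene (0.003 M), rt → 40 °C
Reagents that add atoms: none
Why: Intramolecular Horner–Wadsworth–Emmons olefination closes the seven-membered lactone, the ring forcing the Z geometry (C1 cis to C8), and the aldehyde reacts far faster than the methyl ketone.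

Step 11
Reactants: 17 furan-fused oxepinone
Product: 20 (4S,6S)-bicyclic dilactone: 8-acetoxy butenolide (C12=O, C7=C11, C11–CH2OPMB) fused at C7–C8 to the seven-membered (Z)-enoate lactone, C8 epimers, via endoperoxide 18 (not isolated), via hydroxybutenolide 19 (not isolated)
Conditions: O2, hν (visible), tetraphenylporphyrin (cat.), CH2Cl2, −78 °C; i-Pr2NEt, −78 → 0 °C; then Ac2O, DMAP (cat.), 0 °C
Reagents that add atoms: dioxygen, O=O; acetic anhydride, CC(=O)OC(C)=O
Why: [4+2] addition of singlet oxygen to the furan gives 18, base removes its only α-hydrogen (C12–H, Kornblum–DeLaMare fragmentation) so that C12 becomes the lactone carbonyl and C8 the hemiacetal carbon of 19, and the hemiacetal hydroxyl is acetylated in the same flask.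

Step 12
Reactants: 20 (4S,6S)-bicyclic dilactone
Product: 22 (4S,6S,10S)-tricyclic alcohol: the target skeleton with free C6–OH and C13–OPMB, via ten-membered diketone 21 (not isolated)
Conditions: LiN(SiMe3)2 (1.05 equiv), THF (0.005 M), −78 °C → rt
Reagents that add atoms: none
Why: Proposed new method: kinetic deprotonation of the C2 methyl gives the lithium enolate, whose carbon adds to the lactone carbonyl C1 through a seven-membered transition state (7-exo-trig); the bridged hemiketal alkoxide expels the C6 oxygen, so the seven-membered lactone is expanded to the ten-membered carbocycle and C1–C2 is formed (diketone 21, which protonates the C6 alkoxide and becomes the lithium diketonate), the closest known reaction types being the Baker–Venkataraman O-to-C acyl migration and the Claisen acylation of ketone enolates by lactones. The diketonate oxygen on C3 then closes the furanone by a 5-exo-trig SN2′ attack on C10 with loss of acetate from C8 (closest known type: O-cyclisation of a β-diketone onto an allylic leaving group to a 2-vinyl-3(2H)-furanone), which also makes the C8=C9 enol-lactone double bond, its geometry being fixed by the ring. The new stereocentre C10 is controlled by C6: in the transition state the array C10–C9–C8–C7–C6 is close to planar and U-shaped, C6–H takes the inside position (allylic 1,3-strain), and the chain C5–C4–C3 with the attacking oxygen is thereby held on the face that gives 10S. The selectivities needed are methyl over methine enolisation (kinetic base at −78 °C, C4 untouched), C1 over C12 and the acetate carbonyl (only C1 is reached through a seven-membered transition state), oxygen attack at C10 over closure of C2 or of the C1 oxygen on C8 (both need substitution at the fully substituted acetal carbon, which has no SN2 path under these non-ionising conditions), and diketonate over the C6 hydroxyl (one equivalent of base leaves the alcohol neutral).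

Step 13
Reactants: 8 ethyl 2-(bromomethyl)acrylate
Product: 23 ethyl 2-{[(4-methoxybenzyl)oxy]methyl}acrylate
Conditions: 4-MeOC6H4CH2OH, DABCO (cat.), Et3N, CH2Cl2, rt
Reagents that add atoms: 4-methoxybenzyl alcohol, COc1ccc(CO)cc1
Why: Amine-mediated substitution of the allylic bromide by the alcohol (two successive SN2′ steps through the allylammonium salt) is the standard route to 2-(alkoxymethyl)acrylates.

Step 14
Reactants: 23 ethyl 2-{[(4-methoxybenzyl)oxy]methyl}acrylate
Product: 24 2-{[(4-methoxybenzyl)oxy]methyl}acrylic acid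
Conditions: LiOH, THF–H2O, 0 °C; then HCl (aq.) to pH 3
Reagents that add atoms: lithium hydroxide, [Li+].[OH-]
Why: Saponification of the ethyl ester, to which the PMB ether is stable.

Step 15
Reactants: 22 (4S,6S,10S)-tricyclic alcohol; 24 2-{[(4-methoxybenzyl)oxy]methyl}acrylic acid
Product: 25 (4S,6S,10S)-bis-PMB ether of the target: C6 ester of 24, C13–OPMB
Conditions: DCC, DMAP (cat.), CH2Cl2, 0 °C → rt
Reagents that add atoms: none
Why: Steglich esterification of the secondary C6 hydroxyl, which keeps the C6 configuration because the C6–O bond is not broken.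

Step 16
Reactants: 25 bis-PMB ether
Product: 26 target, (4S,6S,10S)
Conditions: DDQ (3 equiv), CH2Cl2–pH 7 buffer, 0 °C → rt
Reagents that add atoms: none
Why: Oxidative cleavage of both PMB ethers by DDQ (hydride abstraction, then hydrolysis), which the electron-poor enol lactone, furanone and acrylate should tolerate.

**Compound list**

1 | methyl 4,4-dimethoxy-3-oxobutanoate | COC(OC)C(=O)CC(=O)OC | starting material
2 | 1,3-dichloropropan-2-one | ClCC(=O)CCl | starting material
3 | methyl 4-(chloromethyl)-2-(dimethoxymethyl)-4-hydroxy-4,5-dihydrofuran-3-carboxylate (racemic) | COC(=O)C1=C(C(OC)OC)OCC1(O)CCl | intermediate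
4 | methyl 4-(chloromethyl)-2-(dimethoxymethyl)furan-3-carboxylate | COC(=O)c1c(CCl)coc1C(OC)OC | intermediate
5 | methyl 2-(dimethoxymethyl)-4-{[(4-methoxybenzyl)oxy]methyl}furan-3-carboxylate | COC(=O)c1c(COCc2ccc(OC)cc2)coc1C(OC)OC | intermediate
6 | [2-(dimethoxymethyl)-4-{[(4-methoxybenzyl)oxy]methyl}furan-3-yl]methanol | OCc1c(COCc2ccc(OC)cc2)coc1C(OC)OC | intermediate
7 | 2-(dimethoxymethyl)-4-{[(4-methoxybenzyl)oxy]methyl}furan-3-carbaldehyde | O=Cc1c(COCc2ccc(OC)cc2)coc1C(OC)OC | intermediate
8 | ethyl 2-(bromomethyl)acrylate | C=C(CBr)C(=O)OCC | starting material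
9 | ethyl (4S)-4-[2-(dimethoxymethyl)-4-{[(4-methoxybenzyl)oxy]methyl}furan-3-yl]-2-methylidene-4-[(trimethylsilyl)oxy]butanoate | C=C(C[C@H](O[Si](C)(C)C)c1c(COCc2ccc(OC)cc2)coc1C(OC)OC)C(=O)OCC | intermediate
10 | ethyl (4S)-4-hydroxy-4-[2-(dimethoxymethyl)-4-{[(4-methoxybenzyl)oxy]methyl}furan-3-yl]-2-methylidenebutanoate | C=C(C[C@H](O)c1c(COCc2ccc(OC)cc2)coc1C(OC)OC)C(=O)OCC | intermediate
11 | (5S)-5-[2-(dimethoxymethyl)-4-{[(4-methoxybenzyl)oxy]methyl}furan-3-yl]-3-methylideneoxolan-2-one | C=C1C[C@@H](c2c(COCc3ccc(OC)cc3)coc2C(OC)OC)OC1=O | intermediate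
12 | (3S,5S)-5-[2-(dimethoxymethyl)-4-{[(4-methoxybenzyl)oxy]methyl}furan-3-yl]-3-methyloxolan-2-one | C[C@H]1C[C@@H](c2c(COCc3ccc(OC)cc3)coc2C(OC)OC)OC1=O | intermediate
13 | (3S,5S)-5-hydroxy-5-[2-(dimethoxymethyl)-4-{[(4-methoxybenzyl)oxy]methyl}furan-3-yl]-3-methylpentan-2-one | CC(=O)[C@@H](C)C[C@H](O)c1c(COCc2ccc(OC)cc2)coc1C(OC)OC | intermediate
14 | 2-(diethoxyphosphoryl)propanoic acid (racemic) | CC(C(=O)O)P(=O)(OCC)OCC | starting material
15 | (1S,3S)-1-[2-(dimethoxymethyl)-4-{[(4-methoxybenzyl)oxy]methyl}furan-3-yl]-3-methyl-4-oxopentyl 2-(diethoxyphosphoryl)propanoate | CC(=O)[C@@H](C)C[C@H](OC(=O)C(C)P(=O)(OCC)OCC)c1c(COCc2ccc(OC)cc2)coc1C(OC)OC | intermediate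
16 | (1S,3S)-1-[2-formyl-4-{[(4-methoxybenzyl)oxy]methyl}furan-3-yl]-3-methyl-4-oxopentyl 2-(diethoxyphosphoryl)propanoate | CC(=O)[C@@H](C)C[C@H](OC(=O)C(C)P(=O)(OCC)OCC)c1c(COCc2ccc(OC)cc2)coc1C=O | intermediate
17 | (4S,6S)-furan-fused (Z)-oxepinone (lactone O–C1(=O)–C10(CH3)=C9H on furan C8/C7, C6 bearing the 2-methyl-3-oxobutyl chain) | CC(=O)[C@@H](C)C[C@@H]1OC(=O)/C(C)=C\c2occ(COCc3ccc(OC)cc3)c21 | intermediate
18 | (4S,6S)-furan 8,12-endoperoxide of 17 | CC(=O)[C@@H](C)C[C@@H]1OC(=O)/C(C)=C\C23OOC(O2)C(COCc4ccc(OC)cc4)=C13 | intermediate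
19 | (4S,6S)-8-hydroxy butenolide fused to the seven-membered lactone (C8 epimers) | CC(=O)[C@@H](C)C[C@@H]1OC(=O)/C(C)=C\C2(O)OC(=O)C(COCc3ccc(OC)cc3)=C12 | intermediate
20 | (4S,6S)-8-acetoxy butenolide fused to the seven-membered lactone (bicyclic dilactone, C8 epimers) | CC(=O)[C@@H](C)C[C@@H]1OC(=O)/C(C)=C\C2(OC(C)=O)OC(=O)C(COCc3ccc(OC)cc3)=C12 | intermediate
21 | (4S,6S)-ten-membered (Z)-enone β-diketone with C6–OH, fused at C7–C8 to the 8-acetoxy butenolide | C[C@H]1C[C@H](O)C2=C(COCc3ccc(OC)cc3)C(=O)OC2(OC(C)=O)/C=C(C)\C(=O)CC1=O | intermediate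
22 | (4S,6S,10S)-tricyclic alcohol (target skeleton, C6–OH, C13–OPMB) | O[C@H]1C[C@H](C)C2=CC(=O)[C@](C)(/C=C3/OC(=O)C(COCc4ccc(OC)cc4)=C31)O2 | intermediate
23 | ethyl 2-{[(4-methoxybenzyl)oxy]methyl}acrylate | C=C(COCc1ccc(OC)cc1)C(=O)OCC | intermediate
24 | 2-{[(4-methoxybenzyl)oxy]methyl}acrylic acid | C=C(COCc1ccc(OC)cc1)C(=O)O | intermediate
25 | (4S,6S,10S)-bis-PMB ether of the target | C=C(COCc1ccc(OC)cc1)C(=O)O[C@H]1C[C@H](C)C2=CC(=O)[C@](C)(/C=C3/OC(=O)C(COCc4ccc(OC)cc4)=C31)O2 | intermediate
26 | CNP0261115.1, (4S,6S,10S) | C=C(CO)C(=O)O[C@H]1C[C@H](C)C2=CC(=O)[C@](C)(/C=C3/OC(=O)C(CO)=C31)O2 | target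

**Step count and risks**

Total step count: 16. Longest linear sequence: 14 (steps 1–12, 15, 16).

Steps most likely to fail:

1. Step 12 (proposed new method). The enolate may add in conjugate fashion to the butenolide or exchange protons (epimerising C4) before the acyl transfer. After the transfer, ionisation at C8 may outrun the SN2′ closure, so that C2 or the C1 oxygen closes on C8. The facial selectivity at C10 may also be low. Fallback from 13, returning at 22, with the two bonds made in separate known steps and the ring closed by an aldol addition on an (E)-enal, in which C1 cannot reach C8: 13 is silylated (t-BuMe2SiCl, imidazole) to the silyl ether F1, the acetal is hydrolysed (aq. oxalic acid) to the aldehyde F2, and a Wittig reaction with 2-(triphenylphosphoranylidene)propanal gives the (E)-enal F3. Intramolecular aldol addition of the methyl-ketone lithium enolate to the aldehyde (LiN(SiMe3)2, THF, −78 °C, high dilution) closes the ten-membered ring to the β-hydroxy ketone F4, and Dess–Martin oxidation gives the β-diketone F5. Singlet-oxygen addition to the furan gives the endoperoxide F6, i-Pr2NEt converts it to the hydroxybutenolide F7, and acetylation gives the acetoxy butenolide F8. Et3N then effects the SN2′ closure of the diketone oxygen on C10 to the silyl ether F9, and HF·pyridine returns 22.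

2. Step 10. Intermolecular olefination (oligomerisation) may compete with closure of the seven-membered ring, and the base may epimerise C4. Fallback from 13, returning at 17, with the ring closed by C–O instead of C=C bond formation: the acetal of 13 is hydrolysed to the hydroxy aldehyde F10 (present as its lactol), a Z-selective Still–Gennari olefination with ethyl 2-[bis(2,2,2-trifluoroethoxy)phosphoryl]propanoate (KN(SiMe3)2, 18-crown-6, THF, −78 °C) gives the (Z)-enoate F11, and acid-catalysed lactonisation (camphorsulfonic acid, toluene) onto the C6 hydroxyl gives 17.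

3. Step 11. Singlet oxygen may add across the furan–alkene diene (C7=C8–C9=C10) instead of the furan 2,5-positions, or the endoperoxide may fragment by another path than loss of the C12 hydrogen. Fallback from 17, returning at 20, with a two-electron oxidation in place of the cycloaddition: N-bromosuccinimide with NaHCO3 in aqueous acetone opens the furan to the (Z)-keto enal F12, NaClO2/NaH2PO4/2-methylbut-2-ene oxidises the aldehyde to the acid, which closes to 19, and acetylation (Ac2O, DMAP) gives 20.

**Further compounds**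

F1 | step 12 | (3S,5S)-5-[(tert-butyldimethylsilyl)oxy]-5-[2-(dimethoxymethyl)-4-{[(4-methoxybenzyl)oxy]methyl}furan-3-yl]-3-methylpentan-2-one | CC(=O)[C@@H](C)C[C@H](O[Si](C)(C)C(C)(C)C)c1c(COCc2ccc(OC)cc2)coc1C(OC)OC
F2 | step 12 | 3-[(1S,3S)-1-[(tert-butyldimethylsilyl)oxy]-3-methyl-4-oxopentyl]-4-{[(4-methoxybenzyl)oxy]methyl}furan-2-carbaldehyde | CC(=O)[C@@H](C)C[C@H](O[Si](C)(C)C(C)(C)C)c1c(COCc2ccc(OC)cc2)coc1C=O
F3 | step 12 | (E)-3-{3-[(1S,3S)-1-[(tert-butyldimethylsilyl)oxy]-3-methyl-4-oxopentyl]-4-{[(4-methoxybenzyl)oxy]methyl}furan-2-yl}-2-methylprop-2-enal | CC(=O)[C@@H](C)C[C@H](O[Si](C)(C)C(C)(C)C)c1c(COCc2ccc(OC)cc2)coc1/C=C(\C)C=O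
F4 | step 12 | (4S,6S)-furan-fused ten-membered β-hydroxy ketone (C1–OH epimers, (E)-C9=C10, C6–OSiMe2t-Bu) | C[C@H]1C[C@H](O[Si](C)(C)C(C)(C)C)c2c(COCc3ccc(OC)cc3)coc2/C=C(C)/C(O)CC1=O
F5 | step 12 | (4S,6S)-furan-fused ten-membered β-diketone ((E)-C9=C10, C6–OSiMe2t-Bu) | C[C@H]1C[C@H](O[Si](C)(C)C(C)(C)C)c2c(COCc3ccc(OC)cc3)coc2/C=C(C)/C(=O)CC1=O
F6 | step 12 | (4S,6S)-furan 8,12-endoperoxide of F5 | C[C@H]1C[C@H](O[Si](C)(C)C(C)(C)C)C2=C(COCc3ccc(OC)cc3)C4OOC2(O4)/C=C(C)/C(=O)CC1=O
F7 | step 12 | (4S,6S)-8-hydroxy butenolide fused to the ten-membered (E)-enone β-diketone (C8 epimers) | C[C@H]1C[C@H](O[Si](C)(C)C(C)(C)C)C2=C(COCc3ccc(OC)cc3)C(=O)OC2(O)/C=C(C)/C(=O)CC1=O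
F8 | step 12 | (4S,6S)-8-acetoxy butenolide fused to the ten-membered (E)-enone β-diketone (C8 epimers) | C[C@H]1C[C@H](O[Si](C)(C)C(C)(C)C)C2=C(COCc3ccc(OC)cc3)C(=O)OC2(OC(C)=O)/C=C(C)/C(=O)CC1=O
F9 | step 12 | (4S,6S,10S)-tert-butyldimethylsilyl ether of 22 | C[Si](C)(C(C)(C)C)O[C@H]1C[C@H](C)C2=CC(=O)[C@](C)(/C=C3/OC(=O)C(COCc4ccc(OC)cc4)=C31)O2
F10 | step 10 | 3-[(1S,3S)-1-hydroxy-3-methyl-4-oxopentyl]-4-{[(4-methoxybenzyl)oxy]methyl}furan-2-carbaldehyde | CC(=O)[C@@H](C)C[C@H](O)c1c(COCc2ccc(OC)cc2)coc1C=O
F11 | step 10 | ethyl (Z)-3-{3-[(1S,3S)-1-hydroxy-3-methyl-4-oxopentyl]-4-{[(4-methoxybenzyl)oxy]methyl}furan-2-yl}-2-methylprop-2-enoate | CC(=O)[C@@H](C)C[C@H](O)c1c(COCc2ccc(OC)cc2)coc1/C=C(/C)C(=O)OCC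
F12 | step 11 | (4S,6S)-seven-membered (Z)-enoate lactone with C8 ketone and (Z)-C7=C11 bearing C12 aldehyde and CH2OPMB | CC(=O)[C@@H](C)C[C@@H]1OC(=O)/C(C)=C\C(=O)/C1=C(\C=O)COCc1ccc(OC)cc1
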